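**Retrosynthetic overview**

1. The depside ester C(=O)–O bond is cut into the ring A acid (2-benzyloxy-6-heptyl-4-methoxybenzoic acid) and a ring B phenol. Ring B comes from olivetol by formylation; its carboxyl is carried as the aldehyde and its 2-oxygen is methylated after the coupling.
2. The strategy rests on ring A: the methoxy-bearing C4 lies para to the carboxyl-bearing C1, with oxygen at C2 and heptyl at C6. This is the pattern of a 5-carboxy-2-pyrone (pyrone C5, C4, C3, C6 = arene C1, C2, C3, C6) plus a ketene acetal that supplies arene C4 (with its OMe) and C5.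
3. Ring A is therefore made by Diels–Alder reaction of methyl 4-(benzyloxy)-6-heptyl-2-oxo-2H-pyran-5-carboxylate with 1,1-dimethoxyethene (new bonds C3–C4 and C5–C6), followed by loss of CO2 and methanol.
4. The pyrone ring is built first from dimethyl 3-oxoglutarate and octanoyl chloride (C-acylation, lactonisation, O-benzylation). Ring order: pyrone, then ring A; ring B is present in olivetol from the start.

Key step: step 4

Remark: the target is achiral; the only stereocentres on the route are the two bridgeheads of the transient lactone 7, which forms as a racemate and loses both on aromatisation.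

**Route**

Step 1
Reactants: 1 dimethyl 3-oxoglutarate; 2 octanoyl chloride
Product: 3 dimethyl 2-octanoyl-3-oxopentanedioate
Conditions: MgCl2 (1.1 equiv), pyridine (2.2 equiv), CH2Cl2, 0 °C → rt; then 1 M HCl
Reagents that add atoms: none
Why: Soft enolisation of the β-keto ester as its magnesium chelate (Rathke-type C-acylation) sends the acid chloride to carbon C2 of the symmetrical diester, and the tricarbonyl product stays chelated, which should suppress a second acylation.

Step 2
Reactants: 3 dimethyl 2-octanoyl-3-oxopentanedioate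
Product: 4 methyl 6-heptyl-4-hydroxy-2-oxo-2H-pyran-5-carboxylate
Conditions: conc. H2SO4, 0 °C → rt; then ice/H2O
Reagents that add atoms: none
Why: In strong acid the enol oxygen of the octanoyl group closes onto the distal ester (acid-catalysed lactonisation of a 3,5-dioxo ester to a 4-hydroxy-2-pyrone), which is the only six-membered lactone this tricarbonyl can form and leaves the other ester at C5.

Step 3
Reactants: 4 methyl 6-heptyl-4-hydroxy-2-oxo-2H-pyran-5-carboxylate
Product: 5 methyl 4-(benzyloxy)-6-heptyl-2-oxo-2H-pyran-5-carboxylate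
Conditions: BnOH, PPh3, DIAD, THF, 0 °C → rt
Reagents that add atoms: benzyl alcohol, OCc1ccccc1
Why: Mitsunobu etherification of the acidic 4-hydroxy-2-pyrone with a primary alcohol is known to alkylate the 4-oxygen and keep the conjugated 2-pyrone, and it avoids the C3-benzylation that benzyl halides with base tend to give.

Step 4
Reactants: 5 methyl 4-(benzyloxy)-6-heptyl-2-oxo-2H-pyran-5-carboxylate; 6 1,1-dimethoxyethene
Product: 9 methyl 2-(benzyloxy)-6-heptyl-4-methoxybenzoate, via bridged bicyclic lactone 7 (not isolated), via dimethoxycyclohexadiene 8 (not isolated)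
Conditions: 6 (5 equiv), toluene, sealed tube, 120–140 °C
Reagents that add atoms: none
Why: The electron-rich CH2 terminus of the ketene acetal bonds to pyrone C6, which is β to the 5-ester and vinylogous to the lactone carbonyl, while the acetal carbon bonds to C3, so an asynchronous inverse-electron-demand [4+2] cycloaddition (in the limit a Michael addition followed by collapse of the zwitterion) closes the six-membered carbocycle as the bridged lactone 7. Retro-[4+2] loss of CO2 from 7 gives diene 8, and 1,2-elimination of methanol across the acetal carbon and the neighbouring CH2 gives the arene. The closest known reaction type is the conversion of alkyl coumalates and other ester-bearing 2-pyrones into anisates with this same ketene acetal. The ring is closed by intermolecular cycloaddition across C3 and C6 of the pyrone diene, and the two bridgehead stereocentres of 7 are racemic and vanish on aromatisation, so no stereocontrol is needed. The step needs regioselectivity, which the 5-ester and lactone carbonyl secure by making C6 the electrophilic terminus while the benzyloxy group makes C3 the electron-rich one, placing the new methoxy group para to the ester. Because the 4-benzyloxy and 6-heptyl groups make this diene less reactive than a coumalate, an excess of the ketene acetal, a sealed vessel and a high temperature are specified.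

Step 5
Reactants: 9 methyl 2-(benzyloxy)-6-heptyl-4-methoxybenzoate
Product: 10 2-(benzyloxy)-6-heptyl-4-methoxybenzoic acid
Conditions: KOH (10 equiv), DMSO/H2O 4:1, 100 °C; then 2 M HCl, 0 °C
Reagents that add atoms: potassium hydroxide, [K+].[OH-]
Why: Poorly solvated hydroxide in aqueous DMSO should saponify the methyl ester flanked by the benzyloxy and heptyl groups (ester hydrolysis by acyl–oxygen cleavage), while the benzyl and methyl aryl ethers are inert to base.

Step 6
Reactants: 11 olivetol
Product: 13 2,4-dihydroxy-6-pentylbenzaldehyde, via aryl iminium chloride 12 (not isolated)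
Conditions: POCl3 (1.2 equiv), DMF, 0 °C → rt; then H2O, 50 °C
Reagents that add atoms: N,N-dimethylformamide, CN(C)C=O; water, O
Why: Vilsmeier–Haack formylation of a 5-alkylresorcinol is expected at C4, para to one hydroxyl and ortho to the other, rather than at C2 between the two hydroxyls, and hydrolysis of the iminium salt gives the aldehyde.

Step 7
Reactants: 10 2-(benzyloxy)-6-heptyl-4-methoxybenzoic acid; 13 2,4-dihydroxy-6-pentylbenzaldehyde
Product: 15 4-formyl-3-hydroxy-5-pentylphenyl 2-(benzyloxy)-6-heptyl-4-methoxybenzoate, via mixed trifluoroacetic anhydride 14 (not isolated)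
Conditions: TFAA (2.5 equiv), toluene, 0 °C, 15 min; then 13 (1.0 equiv), rt
Reagents that add atoms: none
Why: The mixed anhydride of the hindered, electron-rich acid ionises towards an acylium ion stabilised by the para methoxy group and should acylate the free 4-hydroxyl of 13, whereas the 2-hydroxyl is tied up in a hydrogen bond to the formyl group (mixed-anhydride depside esterification).

Step 8
Reactants: 15 4-formyl-3-hydroxy-5-pentylphenyl 2-(benzyloxy)-6-heptyl-4-methoxybenzoate
Product: 16 4-formyl-3-methoxy-5-pentylphenyl 2-(benzyloxy)-6-heptyl-4-methoxybenzoate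
Conditions: MeI (3 equiv), K2CO3 (1.5 equiv), acetone, 50 °C
Reagents that add atoms: iodomethane, CI
Why: The only free phenol, made acidic by the ortho formyl group, is deprotonated by K2CO3 and O-methylated (Williamson etherification), while the depside ester is shielded by the two ortho substituents of ring A.

Step 9
Reactants: 16 4-formyl-3-methoxy-5-pentylphenyl 2-(benzyloxy)-6-heptyl-4-methoxybenzoate
Product: 17 4-{[2-(benzyloxy)-6-heptyl-4-methoxybenzoyl]oxy}-2-methoxy-6-pentylbenzoic acid
Conditions: NaClO2, NaH2PO4, 2-methyl-2-butene, tBuOH/THF/H2O, 0 °C → rt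
Reagents that add atoms: sodium chlorite, [Na+].[O-]Cl=O
Why: Pinnick oxidation converts the hindered aryl aldehyde into the acid without touching the ethers or the aryl ester, and the alkene scavenger removes the hypochlorous acid that would otherwise chlorinate the electron-rich rings.

Step 10
Reactants: 17 4-{[2-(benzyloxy)-6-heptyl-4-methoxybenzoyl]oxy}-2-methoxy-6-pentylbenzoic acid
Product: 18 4-[(6-heptyl-2-hydroxy-4-methoxybenzoyl)oxy]-2-methoxy-6-pentylbenzoic acid
Conditions: H2 (1 atm), 10% Pd/C, EtOAc, rt
Reagents that add atoms: none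
Why: Hydrogenolysis of the aryl benzyl ether over Pd/C is neutral and should leave the depside ester, the methyl ethers and the carboxylic acid intact.

**Compound list**

1 | dimethyl 3-oxoglutarate | COC(=O)CC(=O)CC(=O)OC | starting material
2 | octanoyl chloride | CCCCCCCC(=O)Cl | starting material
3 | dimethyl 2-octanoyl-3-oxopentanedioate | CCCCCCCC(=O)C(C(=O)OC)C(=O)CC(=O)OC | intermediate
4 | methyl 6-heptyl-4-hydroxy-2-oxo-2H-pyran-5-carboxylate | CCCCCCCc1oc(=O)cc(O)c1C(=O)OC | intermediate
5 | methyl 4-(benzyloxy)-6-heptyl-2-oxo-2H-pyran-5-carboxylate | CCCCCCCc1oc(=O)cc(OCc2ccccc2)c1C(=O)OC | intermediate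
6 | 1,1-dimethoxyethene | C=C(OC)OC | starting material
7 | methyl 5-(benzyloxy)-1-heptyl-8,8-dimethoxy-3-oxo-2-oxabicyclo[2.2.2]oct-5-ene-6-carboxylate (racemic, not isolated) | CCCCCCCC12CC(OC)(OC)C(C(=O)O1)C(OCc1ccccc1)=C2C(=O)OC | intermediate
8 | methyl 6-(benzyloxy)-2-heptyl-4,4-dimethoxycyclohexa-1,5-diene-1-carboxylate (not isolated) | CCCCCCCC1=C(C(=O)OC)C(OCc2ccccc2)=CC(OC)(OC)C1 | intermediate
9 | methyl 2-(benzyloxy)-6-heptyl-4-methoxybenzoate | CCCCCCCc1cc(OC)cc(OCc2ccccc2)c1C(=O)OC | intermediate
10 | 2-(benzyloxy)-6-heptyl-4-methoxybenzoic acid | CCCCCCCc1cc(OC)cc(OCc2ccccc2)c1C(=O)O | intermediate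
11 | olivetol (5-pentylbenzene-1,3-diol) | CCCCCc1cc(O)cc(O)c1 | starting material
12 | [(2,4-dihydroxy-6-pentylphenyl)methylidene]dimethyliminium chloride (not isolated) | CCCCCc1cc(O)cc(O)c1C=[N+](C)C.[Cl-] | intermediate
13 | 2,4-dihydroxy-6-pentylbenzaldehyde | CCCCCc1cc(O)cc(O)c1C=O | intermediate
14 | 2-(benzyloxy)-6-heptyl-4-methoxybenzoic trifluoroacetic anhydride (not isolated) | CCCCCCCc1cc(OC)cc(OCc2ccccc2)c1C(=O)OC(=O)C(F)(F)F | intermediate
15 | 4-formyl-3-hydroxy-5-pentylphenyl 2-(benzyloxy)-6-heptyl-4-methoxybenzoate | CCCCCCCc1cc(OC)cc(OCc2ccccc2)c1C(=O)Oc1cc(CCCCC)c(C=O)c(O)c1 | intermediate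
16 | 4-formyl-3-methoxy-5-pentylphenyl 2-(benzyloxy)-6-heptyl-4-methoxybenzoate | CCCCCCCc1cc(OC)cc(OCc2ccccc2)c1C(=O)Oc1cc(CCCCC)c(C=O)c(OC)c1 | intermediate
17 | 4-{[2-(benzyloxy)-6-heptyl-4-methoxybenzoyl]oxy}-2-methoxy-6-pentylbenzoic acid | CCCCCCCc1cc(OC)cc(OCc2ccccc2)c1C(=O)Oc1cc(CCCCC)c(C(=O)O)c(OC)c1 | intermediate
18 | 4-[(6-heptyl-2-hydroxy-4-methoxybenzoyl)oxy]-2-methoxy-6-pentylbenzoic acid | CCCCCCCc1cc(OC)cc(O)c1C(=O)Oc1cc(CCCCC)c(C(=O)O)c(OC)c1 | target

**Step count**

Total: 10 steps. Longest linear sequence: 9 steps (steps 1–5 and 7–10, from dimethyl 3-oxoglutarate); ring B joins after one step (step 6).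

**Steps most likely to fail**

Step 4. The cycloaddition may stall because the benzyloxy donor and the 6-heptyl group make the diene less electron-poor and crowd C6, so that oligomerisation of the ketene acetal outruns ring formation. The fallback builds ring A by a formal [3+3] cyclocondensation instead. It sets out from octanoyl chloride 2 and 1,1-dimethoxyethene 6 and comes back at 9. C-acylation of 6 by 2 (Et3N, Et2O, 0 °C) should give the β-keto ketene acetal 1,1-dimethoxydec-1-en-3-one F1. TiCl4-mediated condensation of F1 with 1,3-bis(trimethylsilyloxy)-1-methoxybuta-1,3-diene (CH2Cl2, −78 °C → rt) follows: the terminal diene carbon adds to the acetal carbon and the central carbon condenses with the ketone, which should give methyl 6-heptyl-2-hydroxy-4-methoxybenzoate F2. Benzylation of F2 (BnBr, K2CO3, DMF) returns to 9.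

Step 7. Acylation may be slow at the doubly ortho-substituted carbonyl and may spill over to the chelated 2-hydroxyl, or the acidic medium may begin to cleave the benzyl ether. The fallback differentiates the two phenols of ring B before the coupling and uses a base-mediated acylation. It sets out from aldehyde 13 and acid 10 and comes back at 16, so that step 8 is skipped. MOMCl and iPr2NEt (CH2Cl2, 0 °C) should protect only the free 4-hydroxyl to give 2-hydroxy-4-(methoxymethoxy)-6-pentylbenzaldehyde F3. Methylation (MeI, K2CO3, DMF) gives 2-methoxy-4-(methoxymethoxy)-6-pentylbenzaldehyde F4, and aqueous HCl in THF at 50 °C frees 4-hydroxy-2-methoxy-6-pentylbenzaldehyde F5. Acid 10 is converted with oxalyl chloride and catalytic DMF into 2-(benzyloxy)-6-heptyl-4-methoxybenzoyl chloride F6, which acylates F5 (Et3N, catalytic DMAP, CH2Cl2) to give 16.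

Step 3. The ambident pyrone anion may be alkylated at the 2-oxygen (giving the 4-pyranone isomer) or at C3, favoured by crowding of the 4-oxygen by the neighbouring ester. The fallback puts a silyl group on the pyrone and introduces the benzyl group only on the finished phenol. It sets out from 4 and comes back at 9. Silylation with TIPSOTf and 2,6-lutidine (CH2Cl2, 0 °C) occurs only at oxygen and should settle on the conjugated 2-pyrone, methyl 6-heptyl-2-oxo-4-[(triisopropylsilyl)oxy]-2H-pyran-5-carboxylate F7. Under the conditions of step 4, F7 and 6 should pass through the bridged lactone methyl 1-heptyl-8,8-dimethoxy-3-oxo-5-[(triisopropylsilyl)oxy]-2-oxabicyclo[2.2.2]oct-5-ene-6-carboxylate F8 and the diene methyl 2-heptyl-4,4-dimethoxy-6-[(triisopropylsilyl)oxy]cyclohexa-1,5-diene-1-carboxylate F9 to methyl 6-heptyl-4-methoxy-2-[(triisopropylsilyl)oxy]benzoate F10. One-pot desilylation and benzylation of F10 (CsF, BnBr, DMF) returns to 9.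

**Further compounds**

F1 | step 4 | 1,1-dimethoxydec-1-en-3-one | CCCCCCCC(=O)C=C(OC)OC
F2 | step 4 | methyl 6-heptyl-2-hydroxy-4-methoxybenzoate | CCCCCCCc1cc(OC)cc(O)c1C(=O)OC
F3 | step 7 | 2-hydroxy-4-(methoxymethoxy)-6-pentylbenzaldehyde | CCCCCc1cc(OCOC)cc(O)c1C=O
F4 | step 7 | 2-methoxy-4-(methoxymethoxy)-6-pentylbenzaldehyde | CCCCCc1cc(OCOC)cc(OC)c1C=O
F5 | step 7 | 4-hydroxy-2-methoxy-6-pentylbenzaldehyde | CCCCCc1cc(O)cc(OC)c1C=O
F6 | step 7 | 2-(benzyloxy)-6-heptyl-4-methoxybenzoyl chloride | CCCCCCCc1cc(OC)cc(OCc2ccccc2)c1C(=O)Cl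
F7 | step 3 | methyl 6-heptyl-2-oxo-4-[(triisopropylsilyl)oxy]-2H-pyran-5-carboxylate | CCCCCCCc1oc(=O)cc(O[Si](C(C)C)(C(C)C)C(C)C)c1C(=O)OC
F8 | step 3 | methyl 1-heptyl-8,8-dimethoxy-3-oxo-5-[(triisopropylsilyl)oxy]-2-oxabicyclo[2.2.2]oct-5-ene-6-carboxylate (racemic, not isolated) | CCCCCCCC12CC(OC)(OC)C(C(=O)O1)C(O[Si](C(C)C)(C(C)C)C(C)C)=C2C(=O)OC
F9 | step 3 | methyl 2-heptyl-4,4-dimethoxy-6-[(triisopropylsilyl)oxy]cyclohexa-1,5-diene-1-carboxylate (not isolated) | CCCCCCCC1=C(C(=O)OC)C(O[Si](C(C)C)(C(C)C)C(C)C)=CC(OC)(OC)C1
F10 | step 3 | methyl 6-heptyl-4-methoxy-2-[(triisopropylsilyl)oxy]benzoate | CCCCCCCc1cc(OC)cc(O[Si](C(C)C)(C(C)C)C(C)C)c1C(=O)OC
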